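The ten-membered carbocycle (C1–C10) is opened at C9–C10. C9 is a secondary allylic carbinol next to the methyl-bearing C10 of the Z C1=C10 alkene, so this bond can come from a C9 aldehyde and a Z-2-iodoalkene at C10. A Nozaki–Hiyama–Kishi cyclisation forms that bond, the C9 stereocentre and the ring in one operation, with the α-methylene-γ-lactone (C6, C7, C11–C13) already in place. The precursor is an open-chain methylene lactone: C7 carries the CH2CHO arm (C8–C9) and C6 the E-trisubstituted dienyl chain that ends in the C2 silyl ether and the Z iodoalkene. The ester side chain is attached last.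

Key step: step 15

Numbering: germacrane numbering; C1–C10 ring carbons, C11 lactone α-carbon, C12 lactone carbonyl, C13 exocyclic methylene, C14 methyl on C10, C15 methyl on C4.

Assumption: the facial sense of the two catalyst-controlled carbonyl additions (steps 3 and 8) is taken from the usual transition-state models for these catalysts; should a first run show the opposite sense, the mirror-image catalyst is used and nothing else changes.

Step 1
Reactants: 1 but-2-yn-1-ol
Product: 3 (2Z)-3-iodobut-2-en-1-ol, via cyclic alkenylalanate 2 (not isolated)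
Conditions: NaAlH2(OCH2CH2OMe)2, THF, 0 °C to rt; then I2, THF, −78 °C
Reagents that add atoms: iodine, SMILES [I][I]
Why: Hydroxyl-directed trans-hydroalumination of the propargylic alcohol puts aluminium on C3 on the side of the carbinol carbon and iodine replaces it with retention (hydroalumination–iodination), which fixes the Z iodoalkene that becomes C1=C10.

Step 2
Reactants: 3 (2Z)-3-iodobut-2-en-1-ol
Product: 4 (2Z)-3-iodobut-2-enal
Conditions: activated MnO2, CH2Cl2, rt; solution used directly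
Reagents that add atoms: none
Why: Allylic oxidation with MnO2 is neutral and should leave the Z iodoalkene unchanged.

Step 3
Reactants: 4 (2Z)-3-iodobut-2-enal
Product: 5 (4R,5Z)-6-iodohept-5-en-1-yn-4-ol
Conditions: allenylboronic acid pinacol ester, (R)-3,3'-bis(2,4,6-triisopropylphenyl)-1,1'-binaphthyl-2,2'-diyl hydrogen phosphate (5 mol%), 4 Å MS, toluene, −20 °C; aqueous work-up
Reagents that add atoms: allenylboronic acid pinacol ester, SMILES C=C=CB1OC(C)(C)C(C)(C)O1
Why: Chiral-phosphoric-acid-catalysed propargylation of the aldehyde by the allenylboronate through a closed six-membered transition state; the catalyst should steer attack to the Re face of the enal and so set C2 as R, and the nearly neutral conditions should spare the Z iodoalkene.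

Step 4
Reactants: 5 (4R,5Z)-6-iodohept-5-en-1-yn-4-ol
Product: 6 tert-butyl{[(4R,5Z)-6-iodohept-5-en-1-yn-4-yl]oxy}dimethylsilane
Conditions: TBSOTf, 2,6-lutidine, CH2Cl2, −78 °C
Reagents that add atoms: tert-butyldimethylsilyl triflate, SMILES CC(C)(C)[Si](C)(C)OS(=O)(=O)C(F)(F)F
Why: Silylation of the secondary allylic alcohol gives the C2 TBS ether, which is carried unchanged to the last step.

Step 5
Reactants: 6 tert-butyl{[(4R,5Z)-6-iodohept-5-en-1-yn-4-yl]oxy}dimethylsilane
Product: 8 methyl (2E,5R,6Z)-5-{[tert-butyl(dimethyl)silyl]oxy}-7-iodo-3-methylocta-2,6-dienoate, via alkenyl(dimethyl)alane 7 (not isolated)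
Conditions: Me3Al, Cp2ZrCl2 (cat.), CH2Cl2, 0 °C to rt; then ClCO2Me, 0 °C to rt
Reagents that add atoms: trimethylaluminium, SMILES C[Al](C)C; methyl chloroformate, SMILES COC(=O)Cl
Why: Zirconocene-catalysed syn-methylalumination of the terminal alkyne (carboalumination) places methyl on C4 and aluminium on C5 on the same side, and acylation of the alkenylalane with retention fixes the E C4=C5 alkene; the internal iodoalkene should not react.

Step 6
Reactants: 8 methyl (2E,5R,6Z)-5-{[tert-butyl(dimethyl)silyl]oxy}-7-iodo-3-methylocta-2,6-dienoate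
Product: 9 (2E,5R,6Z)-5-{[tert-butyl(dimethyl)silyl]oxy}-7-iodo-3-methylocta-2,6-dien-1-ol
Conditions: i-Bu2AlH, CH2Cl2, −78 °C
Reagents that add atoms: none
Why: 1,2-Reduction of the enoate with i-Bu2AlH should give the allylic alcohol without touching the alkenyl iodide or the silyl ether.

Step 7
Reactants: 9 (2E,5R,6Z)-5-{[tert-butyl(dimethyl)silyl]oxy}-7-iodo-3-methylocta-2,6-dien-1-ol
Product: 10 (2E,5R,6Z)-5-{[tert-butyl(dimethyl)silyl]oxy}-7-iodo-3-methylocta-2,6-dienal
Conditions: activated MnO2, CH2Cl2, rt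
Reagents that add atoms: none
Why: Allylic oxidation with MnO2 should give the E enal (C6 aldehyde) without isomerising either alkene.

Step 8
Reactants: 10 (2E,5R,6Z)-5-{[tert-butyl(dimethyl)silyl]oxy}-7-iodo-3-methylocta-2,6-dienal; 11 methyl prop-2-ynoate
Product: 12 methyl (4R,5E,8R,9Z)-8-{[tert-butyl(dimethyl)silyl]oxy}-4-hydroxy-10-iodo-6-methylundeca-5,9-dien-2-ynoate
Conditions: Me2Zn, (S,S)-2,6-bis{[2-(hydroxydiphenylmethyl)pyrrolidin-1-yl]methyl}-4-methylphenol (ProPhenol, 10 mol%), toluene, 4 °C; aq. NH4Cl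
Reagents that add atoms: none
Why: Dinuclear zinc–ProPhenol-catalysed addition of the zinc acetylide of the propiolate to the enal, a reaction type suited to unsaturated aldehydes; the catalyst should deliver the alkynyl group to the Si face and so set the C6 carbinol centre (R in this intermediate).

Step 9
Reactants: 12 methyl (4R,5E,8R,9Z)-8-{[tert-butyl(dimethyl)silyl]oxy}-4-hydroxy-10-iodo-6-methylundeca-5,9-dien-2-ynoate
Product: 14 (5S)-5-[(1E,4R,5Z)-4-{[tert-butyl(dimethyl)silyl]oxy}-6-iodo-2-methylhepta-1,5-dien-1-yl]furan-2(5H)-one, via Z-hydroxy enoate 13 (not isolated)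
Conditions: H2 (1 atm), Pd/CaCO3 poisoned with Pb(OAc)2, quinoline, EtOAc, rt; then PPTS (cat.), CH2Cl2, rt
Reagents that add atoms: none
Why: Lindlar semi-hydrogenation should give the Z enoate, in which hydroxyl and ester are cis and lactonise to the butenolide; C6 is not touched.

Step 10
Reactants: 14 (5S)-5-[(1E,4R,5Z)-4-{[tert-butyl(dimethyl)silyl]oxy}-6-iodo-2-methylhepta-1,5-dien-1-yl]furan-2(5H)-one
Product: 16 (4R,5S)-5-[(1E,4R,5Z)-4-{[tert-butyl(dimethyl)silyl]oxy}-6-iodo-2-methylhepta-1,5-dien-1-yl]-4-ethenyloxolan-2-one, via silyl ketene acetal 15 (not isolated)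
Conditions: CH2=CHMgBr, CuBr·SMe2, Me3SiCl, THF, −78 °C; aq. NH4Cl
Reagents that add atoms: vinylmagnesium bromide, SMILES C=C[Mg]Br
Why: Copper-mediated conjugate addition of the vinyl Grignard reagent to the butenolide, accelerated by Me3SiCl so that it outruns γ-deprotonation; the reagent should enter anti to the C6 side chain and set C7 trans to C6.

Step 11
Reactants: 16 (4R,5S)-5-[(1E,4R,5Z)-4-{[tert-butyl(dimethyl)silyl]oxy}-6-iodo-2-methylhepta-1,5-dien-1-yl]-4-ethenyloxolan-2-one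
Product: 18 (4S,5S)-5-[(1E,4R,5Z)-4-{[tert-butyl(dimethyl)silyl]oxy}-6-iodo-2-methylhepta-1,5-dien-1-yl]-4-(2-hydroxyethyl)oxolan-2-one, via B-alkyl-9-BBN adduct 17 (not isolated)
Conditions: 9-BBN, THF, 0 °C to rt; then NaBO3·4H2O, H2O, rt
Reagents that add atoms: sodium perborate, SMILES [Na+].[Na+].O[B-]1(O)OO[B-](O)(O)OO1
Why: Hydroboration–oxidation; 9-BBN should react only with the monosubstituted vinyl group in the anti-Markovnikov sense and leave the trisubstituted alkene, the iodoalkene and the lactone alone.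

Step 12
Reactants: 18 (4S,5S)-5-[(1E,4R,5Z)-4-{[tert-butyl(dimethyl)silyl]oxy}-6-iodo-2-methylhepta-1,5-dien-1-yl]-4-(2-hydroxyethyl)oxolan-2-one
Product: 19 (4S,5S)-5-[(1E,4R,5Z)-4-{[tert-butyl(dimethyl)silyl]oxy}-6-iodo-2-methylhepta-1,5-dien-1-yl]-4-{2-[(triethylsilyl)oxy]ethyl}oxolan-2-one
Conditions: Et3SiCl, imidazole, CH2Cl2, 0 °C
Reagents that add atoms: chlorotriethylsilane, SMILES CC[Si](Cl)(CC)CC
Why: Silylation of the primary alcohol shields it from the enolate chemistry of the next step and prevents translactonisation.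

Step 13
Reactants: 19 (4S,5S)-5-[(1E,4R,5Z)-4-{[tert-butyl(dimethyl)silyl]oxy}-6-iodo-2-methylhepta-1,5-dien-1-yl]-4-{2-[(triethylsilyl)oxy]ethyl}oxolan-2-one
Product: 22 (4S,5R)-5-[(1E,4R,5Z)-4-{[tert-butyl(dimethyl)silyl]oxy}-6-iodo-2-methylhepta-1,5-dien-1-yl]-3-methylidene-4-{2-[(triethylsilyl)oxy]ethyl}oxolan-2-one, via Mannich base 20 (not isolated), via trimethylammonium iodide 21 (not isolated)
Conditions: LiN(i-Pr)2, THF, −78 °C; CH2=NMe2 iodide (Eschenmoser's salt), −78 to 0 °C; then MeI, MeOH, rt; then aq. NaHCO3, CH2Cl2, rt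
Reagents that add atoms: N,N-dimethylmethylideneammonium iodide, SMILES C=[N+](C)C.[I-]
Why: α-Methylenation by Mannich reaction of the lactone lithium enolate with Eschenmoser's salt, then quaternisation and base-induced loss of trimethylamine; the transient C11 centre is erased.

Step 14
Reactants: 22 (4S,5R)-5-[(1E,4R,5Z)-4-{[tert-butyl(dimethyl)silyl]oxy}-6-iodo-2-methylhepta-1,5-dien-1-yl]-3-methylidene-4-{2-[(triethylsilyl)oxy]ethyl}oxolan-2-one
Product: 23 2-{(2R,3S)-2-[(1E,4R,5Z)-4-{[tert-butyl(dimethyl)silyl]oxy}-6-iodo-2-methylhepta-1,5-dien-1-yl]-4-methylidene-5-oxooxolan-3-yl}acetaldehyde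
Conditions: (COCl)2, DMSO, CH2Cl2, −78 to −30 °C; then Et3N, −78 °C to rt
Reagents that add atoms: none
Why: Swern oxidation applied directly to the primary triethylsilyl ether, which the chlorosulfonium reagent cleaves in situ while the secondary TBS ether should stay; C7 is β to the new aldehyde and cannot epimerise.

Step 15
Reactants: 23 2-{(2R,3S)-2-[(1E,4R,5Z)-4-{[tert-butyl(dimethyl)silyl]oxy}-6-iodo-2-methylhepta-1,5-dien-1-yl]-4-methylidene-5-oxooxolan-3-yl}acetaldehyde
Product: 25 (2R,6R,7S,9S)-2-{[tert-butyl(dimethyl)silyl]oxy}-9-hydroxygermacra-1(10)Z,4E,11(13)-trien-12,6-olide, via alkenylchromium dichloride 24 (not isolated)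
Conditions: CrCl2 (10 equiv), NiCl2 (0.1 equiv), degassed DMSO, rt, slow addition of 23 to a final 0.002 M; aqueous work-up
Reagents that add atoms: none
Why: Divalent chromium reduces NiCl2 to zerovalent nickel, which inserts into the C10–I bond with retention of the Z geometry; transmetallation gives the alkenylchromium 24 (trivalent chromium), which adds 1,2 to the C9 aldehyde and is released as the alcohol on work-up. This is a Nozaki–Hiyama–Kishi alkenyl–aldehyde macrocyclisation, a reaction type established for medium-ring allylic alcohols. The ten-membered ring closes by 10-exo-trig attack of C10 on the carbonyl carbon C9, at high dilution so that ring closure outruns dimerisation. The new C9 centre is set under substrate control by C7 of the trans-disubstituted lactone together with the fixed Z C1=C10 and E C4=C5 geometries, which should hold the carbonyl oxygen on the periphery of the forming ring and expose the face leading to the 9S alcohol. The step needs chemoselectivity for the aldehyde over the lactone carbonyl and the methylene lactone, which the weakly basic, aldehyde-selective alkenylchromium reagent secures, and it needs face selectivity at C9, which rests on the conformational bias just named.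

Step 16
Reactants: 26 (2E)-but-2-enal
Product: 28 (2Z)-2-bromobut-2-enal, via 2,3-dibromobutanal 27 (not isolated)
Conditions: Br2, CH2Cl2, 0 °C; then Et3N, 0 °C to rt
Reagents that add atoms: bromine, SMILES BrBr
Why: Bromine addition to the enal followed by dehydrobromination (addition–elimination) should give the more stable Z bromoenal, with the methyl group trans to the formyl group.

Step 17
Reactants: 28 (2Z)-2-bromobut-2-enal
Product: 29 (2Z)-2-bromobut-2-en-1-ol
Conditions: NaBH4, CeCl3·7H2O, MeOH, 0 °C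
Reagents that add atoms: none
Why: Luche 1,2-reduction of the enal should give the allylic alcohol with the alkene geometry unchanged.

Step 18
Reactants: 29 (2Z)-2-bromobut-2-en-1-ol
Product: 30 {[(2Z)-2-bromobut-2-en-1-yl]oxy}(tert-butyl)dimethylsilane
Conditions: TBSCl, imidazole, DMF, rt
Reagents that add atoms: tert-butyldimethylsilyl chloride, SMILES CC(C)(C)[Si](C)(C)Cl
Why: Silylation of the primary allylic alcohol installs the same protecting group as on C2, so that one final step removes both.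

Step 19
Reactants: 30 {[(2Z)-2-bromobut-2-en-1-yl]oxy}(tert-butyl)dimethylsilane
Product: 32 (2Z)-2-({[tert-butyl(dimethyl)silyl]oxy}methyl)but-2-enoic acid, via alkenyllithium 31 (not isolated)
Conditions: t-BuLi (2.1 equiv), Et2O, −78 °C; CO2, −78 °C; cold dilute HCl
Reagents that add atoms: carbon dioxide, SMILES O=C=O
Why: Bromine–lithium exchange and carboxylation of the alkenyllithium both proceed with retention of alkene geometry at −78 °C, so the carboxyl group should end up cis to the methyl group (Z acid).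

Step 20
Reactants: 25 (2R,6R,7S,9S)-2-{[tert-butyl(dimethyl)silyl]oxy}-9-hydroxygermacra-1(10)Z,4E,11(13)-trien-12,6-olide; 32 (2Z)-2-({[tert-butyl(dimethyl)silyl]oxy}methyl)but-2-enoic acid
Product: 34 (2R,6R,7S,9S)-2-{[tert-butyl(dimethyl)silyl]oxy}-9-{[(2Z)-2-({[tert-butyl(dimethyl)silyl]oxy}methyl)but-2-enoyl]oxy}germacra-1(10)Z,4E,11(13)-trien-12,6-olide, via mixed anhydride 33 (not isolated)
Conditions: 32, 2,4,6-trichlorobenzoyl chloride, Et3N, toluene, rt; then 25, DMAP, toluene, rt to 60 °C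
Reagents that add atoms: none
Why: Yamaguchi esterification; acyl transfer from the mixed anhydride to the hindered C9 alcohol leaves the C9–O bond intact (retention) and avoids the carbodiimide conditions under which Z 2-substituted butenoic acids tend to isomerise.

Step 21
Reactants: 34 (2R,6R,7S,9S)-2-{[tert-butyl(dimethyl)silyl]oxy}-9-{[(2Z)-2-({[tert-butyl(dimethyl)silyl]oxy}methyl)but-2-enoyl]oxy}germacra-1(10)Z,4E,11(13)-trien-12,6-olide
Product: 35 (2R,6R,7S,9S)-2-hydroxy-9-{[(2Z)-2-(hydroxymethyl)but-2-enoyl]oxy}germacra-1(10)Z,4E,11(13)-trien-12,6-olide (CNP0273961.1)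
Conditions: HF·pyridine, pyridine, THF, 0 °C to rt
Reagents that add atoms: none
Why: Fluoride-mediated desilylation with buffered HF·pyridine should cleave both TBS ethers without touching the esters, the methylene lactone or the alkene geometries.

Compound list
1 | but-2-yn-1-ol | CC#CCO | starting material
2 | sodium 2,2-bis(2-methoxyethoxy)-3-methyl-2,5-dihydro-1,2-oxaluminol-2-uide (cyclic alkenylalanate) | CC1=CCO[Al-]1(OCCOC)OCCOC.[Na+] | intermediate
3 | (2Z)-3-iodobut-2-en-1-ol | C/C(I)=C/CO | intermediate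
4 | (2Z)-3-iodobut-2-enal | C/C(I)=C/C=O | intermediate
5 | (4R,5Z)-6-iodohept-5-en-1-yn-4-ol | C#CC[C@@H](O)/C=C(/C)I | intermediate
6 | tert-butyl{[(4R,5Z)-6-iodohept-5-en-1-yn-4-yl]oxy}dimethylsilane | C#CC[C@@H](O[Si](C)(C)C(C)(C)C)/C=C(/C)I | intermediate
7 | [(1E,4R,5Z)-4-{[tert-butyl(dimethyl)silyl]oxy}-6-iodo-2-methylhepta-1,5-dien-1-yl]dimethylalane | C[Al](C)/C=C(\C)C[C@@H](O[Si](C)(C)C(C)(C)C)/C=C(/C)I | intermediate
8 | methyl (2E,5R,6Z)-5-{[tert-butyl(dimethyl)silyl]oxy}-7-iodo-3-methylocta-2,6-dienoate | COC(=O)/C=C(\C)C[C@@H](O[Si](C)(C)C(C)(C)C)/C=C(/C)I | intermediate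
9 | (2E,5R,6Z)-5-{[tert-butyl(dimethyl)silyl]oxy}-7-iodo-3-methylocta-2,6-dien-1-ol | OC/C=C(\C)C[C@@H](O[Si](C)(C)C(C)(C)C)/C=C(/C)I | intermediate
10 | (2E,5R,6Z)-5-{[tert-butyl(dimethyl)silyl]oxy}-7-iodo-3-methylocta-2,6-dienal | O=C/C=C(\C)C[C@@H](O[Si](C)(C)C(C)(C)C)/C=C(/C)I | intermediate
11 | methyl prop-2-ynoate | C#CC(=O)OC | starting material
12 | methyl (4R,5E,8R,9Z)-8-{[tert-butyl(dimethyl)silyl]oxy}-4-hydroxy-10-iodo-6-methylundeca-5,9-dien-2-ynoate | COC(=O)C#C[C@H](O)/C=C(\C)C[C@@H](O[Si](C)(C)C(C)(C)C)/C=C(/C)I | intermediate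
13 | methyl (2Z,4S,5E,8R,9Z)-8-{[tert-butyl(dimethyl)silyl]oxy}-4-hydroxy-10-iodo-6-methylundeca-2,5,9-trienoate | COC(=O)/C=C\[C@H](O)/C=C(\C)C[C@@H](O[Si](C)(C)C(C)(C)C)/C=C(/C)I | intermediate
14 | (5S)-5-[(1E,4R,5Z)-4-{[tert-butyl(dimethyl)silyl]oxy}-6-iodo-2-methylhepta-1,5-dien-1-yl]furan-2(5H)-one | O=C1O[C@H](/C=C(\C)C[C@@H](O[Si](C)(C)C(C)(C)C)/C=C(/C)I)C=C1 | intermediate
15 | trimethylsilyl ketene acetal of 16: {[(4S,5S)-4-ethenyl-5-[(1E,4R,5Z)-4-{[tert-butyl(dimethyl)silyl]oxy}-6-iodo-2-methylhepta-1,5-dien-1-yl]-4,5-dihydrofuran-2-yl]oxy}trimethylsilane | C=C[C@H]1C=C(O[Si](C)(C)C)O[C@@H]1/C=C(\C)C[C@@H](O[Si](C)(C)C(C)(C)C)/C=C(/C)I | intermediate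
16 | (4R,5S)-5-[(1E,4R,5Z)-4-{[tert-butyl(dimethyl)silyl]oxy}-6-iodo-2-methylhepta-1,5-dien-1-yl]-4-ethenyloxolan-2-one | C=C[C@H]1CC(=O)O[C@@H]1/C=C(\C)C[C@@H](O[Si](C)(C)C(C)(C)C)/C=C(/C)I | intermediate
17 | B-alkyl-9-BBN adduct of 16 (boron on C9, 4,5-trans lactone) | C(C[C@H]1CC(=O)O[C@@H]1/C=C(\C)C[C@@H](O[Si](C)(C)C(C)(C)C)/C=C(/C)I)B1C2CCCC1CCC2 | intermediate
18 | (4S,5S)-5-[(1E,4R,5Z)-4-{[tert-butyl(dimethyl)silyl]oxy}-6-iodo-2-methylhepta-1,5-dien-1-yl]-4-(2-hydroxyethyl)oxolan-2-one | OCC[C@H]1CC(=O)O[C@@H]1/C=C(\C)C[C@@H](O[Si](C)(C)C(C)(C)C)/C=C(/C)I | intermediate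
19 | (4S,5S)-5-[(1E,4R,5Z)-4-{[tert-butyl(dimethyl)silyl]oxy}-6-iodo-2-methylhepta-1,5-dien-1-yl]-4-{2-[(triethylsilyl)oxy]ethyl}oxolan-2-one | CC[Si](CC)(CC)OCC[C@H]1CC(=O)O[C@@H]1/C=C(\C)C[C@@H](O[Si](C)(C)C(C)(C)C)/C=C(/C)I | intermediate
20 | Mannich base: 3-[(dimethylamino)methyl] derivative of 19, 3,4-trans | CC[Si](CC)(CC)OCC[C@H]1[C@H](CN(C)C)C(=O)O[C@@H]1/C=C(\C)C[C@@H](O[Si](C)(C)C(C)(C)C)/C=C(/C)I | intermediate
21 | trimethylammonium iodide of 20 | CC[Si](CC)(CC)OCC[C@H]1[C@H](C[N+](C)(C)C)C(=O)O[C@@H]1/C=C(\C)C[C@@H](O[Si](C)(C)C(C)(C)C)/C=C(/C)I.[I-] | intermediate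
22 | (4S,5R)-5-[(1E,4R,5Z)-4-{[tert-butyl(dimethyl)silyl]oxy}-6-iodo-2-methylhepta-1,5-dien-1-yl]-3-methylidene-4-{2-[(triethylsilyl)oxy]ethyl}oxolan-2-one | CC[Si](CC)(CC)OCC[C@H]1C(=C)C(=O)O[C@@H]1/C=C(\C)C[C@@H](O[Si](C)(C)C(C)(C)C)/C=C(/C)I | intermediate
23 | 2-{(2R,3S)-2-[(1E,4R,5Z)-4-{[tert-butyl(dimethyl)silyl]oxy}-6-iodo-2-methylhepta-1,5-dien-1-yl]-4-methylidene-5-oxooxolan-3-yl}acetaldehyde | O=CC[C@H]1C(=C)C(=O)O[C@@H]1/C=C(\C)C[C@@H](O[Si](C)(C)C(C)(C)C)/C=C(/C)I | intermediate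
24 | Z-alkenylchromium dichloride from 23 (CrCl2 in place of iodine on C10) | O=CC[C@H]1C(=C)C(=O)O[C@@H]1/C=C(\C)C[C@@H](O[Si](C)(C)C(C)(C)C)/C=C(/C)[Cr](Cl)Cl | intermediate
25 | (2R,6R,7S,9S)-2-{[tert-butyl(dimethyl)silyl]oxy}-9-hydroxygermacra-1(10)Z,4E,11(13)-trien-12,6-olide | C=C1C(=O)O[C@@H]2/C=C(\C)C[C@@H](O[Si](C)(C)C(C)(C)C)/C=C(/C)[C@@H](O)C[C@@H]12 | intermediate
26 | (2E)-but-2-enal | C/C=C/C=O | starting material
27 | 2,3-dibromobutanal (mixture of diastereomers) | CC(Br)C(Br)C=O | intermediate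
28 | (2Z)-2-bromobut-2-enal | C/C=C(\Br)C=O | intermediate
29 | (2Z)-2-bromobut-2-en-1-ol | C/C=C(\Br)CO | intermediate
30 | {[(2Z)-2-bromobut-2-en-1-yl]oxy}(tert-butyl)dimethylsilane | C/C=C(\Br)CO[Si](C)(C)C(C)(C)C | intermediate
31 | (1-{[tert-butyl(dimethyl)silyl]oxy}but-2-en-2-yl)lithium, lithium cis to the methyl group | C/C=C(\[Li])CO[Si](C)(C)C(C)(C)C | intermediate
32 | (2Z)-2-({[tert-butyl(dimethyl)silyl]oxy}methyl)but-2-enoic acid | C/C=C(\C(=O)O)CO[Si](C)(C)C(C)(C)C | intermediate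
33 | mixed anhydride of 32 with 2,4,6-trichlorobenzoic acid | C/C=C(\C(=O)OC(=O)c1c(Cl)cc(Cl)cc1Cl)CO[Si](C)(C)C(C)(C)C | intermediate
34 | (2R,6R,7S,9S)-2-{[tert-butyl(dimethyl)silyl]oxy}-9-{[(2Z)-2-({[tert-butyl(dimethyl)silyl]oxy}methyl)but-2-enoyl]oxy}germacra-1(10)Z,4E,11(13)-trien-12,6-olide | C=C1C(=O)O[C@@H]2/C=C(\C)C[C@@H](O[Si](C)(C)C(C)(C)C)/C=C(/C)[C@@H](OC(=O)/C(=C\C)CO[Si](C)(C)C(C)(C)C)C[C@@H]12 | intermediate
35 | (2R,6R,7S,9S)-2-hydroxy-9-{[(2Z)-2-(hydroxymethyl)but-2-enoyl]oxy}germacra-1(10)Z,4E,11(13)-trien-12,6-olide (CNP0273961.1) | C=C1C(=O)O[C@@H]2/C=C(\C)C[C@@H](O)/C=C(/C)[C@@H](OC(=O)/C(=C\C)CO)C[C@@H]12 | target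

Total step count: 21. Longest linear sequence: 17 steps (steps 1–15, 20 and 21); steps 16–19 make the side-chain acid separately.

Steps most likely to fail

Step 15. The ring closure may show poor facial selectivity at C9 and deliver mainly the other carbinol epimer; slow closure could also let protodehalogenation or dimerisation compete. Fallback for the stereochemical problem: setting out from 23, the same cyclisation then furnishes the C9-epimeric alcohol (2R,6R,7S,9R)-2-{[tert-butyl(dimethyl)silyl]oxy}-9-hydroxygermacra-1(10)Z,4E,11(13)-trien-12,6-olide F1. F1 is esterified with acid 32 under Mitsunobu conditions (PPh3, diisopropyl azodicarboxylate, toluene, 0 °C), which inverts C9 and leads to 34, where the route continues. If both epimers form, 25 (acylation with retention) and F1 (esterification with inversion) converge on 34.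

Step 9. The semi-hydrogenation may be accompanied by hydrogenolysis of the C–I bond or by over-reduction of the enoate. Fallback without hydrogenation: setting out from enal 10, the zinc/ProPhenol catalyst of step 8 adds ethynyltrimethylsilane to give the silylated propargylic alcohol (3R,4E,7R,8Z)-7-{[tert-butyl(dimethyl)silyl]oxy}-9-iodo-5-methyl-1-(trimethylsilyl)deca-4,8-dien-1-yn-3-ol F2. K2CO3 in MeOH removes the C-silyl group and leaves the terminal alkyne (3R,4E,7R,8Z)-7-{[tert-butyl(dimethyl)silyl]oxy}-9-iodo-5-methyldeca-4,8-dien-1-yn-3-ol F3. NaAlH2(OCH2CH2OMe)2 (THF, 0 °C) reduces the propargylic alkyne by hydroxyl-directed hydroalumination to the vinyl carbinol (3S,4E,7R,8Z)-7-{[tert-butyl(dimethyl)silyl]oxy}-9-iodo-5-methyldeca-1,4,8-trien-3-ol F4. Acryloyl chloride and i-Pr2NEt give the acrylate (3S,4E,7R,8Z)-7-{[tert-butyl(dimethyl)silyl]oxy}-9-iodo-5-methyldeca-1,4,8-trien-3-yl prop-2-enoate F5. Ring-closing metathesis with the second-generation Grubbs catalyst (H2IMes)(PCy3)Cl2Ru=CHPh (CH2Cl2, 40 °C) then closes the butenolide and rejoins the route at 14.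

Step 3. Enantiofacial control may be insufficient on this β-iodoenal, or the acid catalyst may cause Z to E isomerisation of the iodoalkene. Fallback by resolution: setting out from 4, a zinc-mediated Barbier propargylation (propargyl bromide, Zn, THF/aq. NH4Cl) gives the racemic alcohol (5Z)-6-iodohept-5-en-1-yn-4-ol F6. Lipase-catalysed acylation (Burkholderia cepacia lipase, vinyl acetate, hexane) should convert the R enantiomer into the acetate (4R,5Z)-6-iodohept-5-en-1-yn-4-yl acetate F7, which is separated from the unreacted S alcohol and methanolysed (K2CO3, MeOH) to 5.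

Further compounds
F1 | step 15 | (2R,6R,7S,9R)-2-{[tert-butyl(dimethyl)silyl]oxy}-9-hydroxygermacra-1(10)Z,4E,11(13)-trien-12,6-olide | C=C1C(=O)O[C@@H]2/C=C(\C)C[C@@H](O[Si](C)(C)C(C)(C)C)/C=C(/C)[C@H](O)C[C@@H]12
F2 | step 9 | (3R,4E,7R,8Z)-7-{[tert-butyl(dimethyl)silyl]oxy}-9-iodo-5-methyl-1-(trimethylsilyl)deca-4,8-dien-1-yn-3-ol | C[Si](C)(C)C#C[C@H](O)/C=C(\C)C[C@@H](O[Si](C)(C)C(C)(C)C)/C=C(/C)I
F3 | step 9 | (3R,4E,7R,8Z)-7-{[tert-butyl(dimethyl)silyl]oxy}-9-iodo-5-methyldeca-4,8-dien-1-yn-3-ol | C#C[C@H](O)/C=C(\C)C[C@@H](O[Si](C)(C)C(C)(C)C)/C=C(/C)I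
F4 | step 9 | (3S,4E,7R,8Z)-7-{[tert-butyl(dimethyl)silyl]oxy}-9-iodo-5-methyldeca-1,4,8-trien-3-ol | C=C[C@H](O)/C=C(\C)C[C@@H](O[Si](C)(C)C(C)(C)C)/C=C(/C)I
F5 | step 9 | (3S,4E,7R,8Z)-7-{[tert-butyl(dimethyl)silyl]oxy}-9-iodo-5-methyldeca-1,4,8-trien-3-yl prop-2-enoate | C=C[C@H](OC(=O)C=C)/C=C(\C)C[C@@H](O[Si](C)(C)C(C)(C)C)/C=C(/C)I
F6 | step 3 | racemic (5Z)-6-iodohept-5-en-1-yn-4-ol | C#CCC(O)/C=C(/C)I
F7 | step 3 | (4R,5Z)-6-iodohept-5-en-1-yn-4-yl acetate | C#CC[C@@H](OC(C)=O)/C=C(/C)I
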